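Late in the noon run target falls back: at 12.0 d it reads 47.1 %, and starting material has returned to 54.3 %. The two share the charge between them, so follow their ratio R, target over starting material.

| flask | starting material | second substrate | solid reagent | remark | time |
|---|---|---|---|---|---|
| noon | 0.050 M | 1 equiv | 2 equiv | run made earlier |  |
| summer | 0.075 M | 1 equiv | 2 equiv | run made earlier |  |
| spring | 0.10 M | 0.50 equiv | 2 equiv | run made earlier |  |
| flask | 0.10 M | 1.00 equiv | 2.00 equiv |  | 12 d |

- noon (time / d: target / %, starting material / %): 0.500: 44.7, 55.8; 1.04: 76.4, 25.0; 1.67: 80.9, 18.8; 3.00: 78.6, 22.4; 6.00: 65.6, 33.0; 12.0: 47.1, 54.3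
- summer (time / d: target / %, starting material / %): 0.500: 43.1, 57.1; 1.04: 78.7, 22.2; 1.67: 87.1, 12.6; 3.00: 85.8, 14.2; 6.00: 71.9, 26.5; 12.0: 54.2, 46.3
- spring (time / d: target / %, starting material / %): 0.500: 38.8, 57.7; 1.25: 83.1, 19.4; 2.50: 89.2, 8.9; 6.00: 77.5, 22.1; 12.0: 59.7, 42.3

(readings scatter by 1 percentage point)

1. time up to 12 d at which target stands highest
2. the amount of target, in percent of the starting material charged, at that time

How high does R climb? At the highest target readings it is 4.30 in noon and 6.91 in summer. In powers of ten, R rises 0.206 over a concentration step of 0.176, and the quotient, which carries the scatter of these readings, is 1.17. Call this n, the powers of ten gained in R per power of ten of starting material at equal equivalents, an apparent order.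

What does n give here? From summer to this flask the step is 0.125, so I reckon R at 9.68, or 90.6 % target. Spring, with half the second substrate, reads 10.0, slightly more, so I keep my 9.68 for this flask.

When? The highest readings stand at 1.67 d in summer and 2.50 d in spring. This flask has summer's equivalents at spring's strength, so I take the midpoint, 2.08 d.

The forecast, later and lower than my reckoning, says 88.5 % at 2.5 d, adding “The peak is flat, so the time is loose”.

The flask gives 91.4 % at 2.14 d.

    starting material + coupling partner ⇌ target (K = 280 /M, k = 1.60 /M/h)
    second substrate + coupling partner ⇌ second product (K = 0.670 /M, k = 2.50 /M/h)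
    solid reagent ⇌ coupling partner, rate k3*(cs3 - [coupling partner]) while solid is left; crystals form when [coupling partner] > cs3 (solubility = 0.0860 M, k = 0.130 /h)
    second substrate ⇌ dormant form (K = 2.30, k = 0.0570 /h)
    coupling partner → decomposed reagent (k = 0.0300 /h)

In this flask R stands at 10.6 at 2.14 d, above my 9.68. The neighbouring flask keeps the equivalents but holds 0.060 M of starting material, 0.0792 powers of ten above noon. With n, R comes to 5.33, or 84.2 % target, and that flask's highest target is 84.6 %.

The earlier runs and the new flask come from a simulation for substances that don't exist; the scatter is artificial.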